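## Structural features

The target is a trans-fused 2,3,3a,6,7,7a-hexahydro-1H-inden-2-one. Cyclohexene ring A (C3a, C4, C5, C6, C7, C7a; C4=C5, ethyl on C4) shares the C3a–C7a bond with cyclopentanone ring B (C1, C2, C3, C3a, C7a; C2 is the carbonyl). The same atom labels are used for the corresponding carbons of all intermediates.

Six stereocentres form one unbroken chain, C3–C3a–C7a(–C1)–C7–C6, with descriptors (1S,3S,3aR,6S,7R,7aR). Ring B is all-trans: the C1 methyl, the C7a–C7 bond, the C3a–C4 bond and the C3 ethyl alternate between the two faces. C7 (ethyl, carboxyl) and C6 (ethyl, E-styryl) are adjacent all-carbon quaternary centres in ring A; the two ethyl groups are cis, as are styryl and carboxyl.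

Fragile points are the enolisable centres C1 and C3 (tolerable because all-trans is the thermodynamic arrangement), the carboxyl group lying γ,δ to both the styryl alkene and C4=C5 (lactonisation under strong acid or electrophiles), and the doubly neopentyl carboxyl carbon, which rules out substitution at the acyl carbon.

The real difficulty is the C6/C7 quaternary pair and its configuration relative to the ring fusion; ring B can be built by trans relay. The key step exploits the fact that C6 carries two alkenyl branches, C5 of the ring alkene and the α-carbon of the styryl group. With vinyl in place of styryl, C6 is a gem-divinyl carbon and not a stereocentre, and joining the C4 methylene to one of the two vinyl groups closes ring A and creates C6 in the same event.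

## Logic of the disconnections

**26 to 25.** The O–CH3 bond of a methyl ester is added in the retrosynthetic sense. The acid must be masked through the organometallic steps, and a methyl ester is the one ester that can later be removed by attack at the alkyl carbon. The forward step must be a dealkylation that leaves the ketone α-centres untouched.

**25 to 23 and 24.** The bond between the styryl β-carbon and the phenyl ring is cut. This turns the styryl group into a vinyl group, so that C6 carries two identical alkenyl groups at the next stage. The forward arylation must attack the terminal carbon only and give the E alkene; C6 has no hydrogen, which leaves only one elimination path.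

**23 to 22.** The C4=C5 double bond is cut. Ring A disappears and C6 ceases to be a stereocentre, so the bicycle with six stereocentres becomes a monocyclic all-trans cyclopentanone with five. The forward closure must choose one of two diastereotopic vinyl groups.

**22 to 17 and 18.** The C3a–C4 bond and the bond from C3 to its ethyl group are cut. Both centres can be set relative to C7a in one operation on an enone, which removes two stereocentres and a four-carbon branch. The forward step needs addition anti to the C7a chain and alkylation of the enolate before it equilibrates.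

**17 to 15.** The ester O–CH3 bond is cut and the C3=C3a double bond is traced back to a C3a–O bond. This oxygen is the relic of the stereocontrolling group of the chiral building block. The forward step must eliminate without moving the double bond into conjugation on the other side, and must leave the C1 methyl trans.

**15 to 12.** The C6–C7 bond is cut, with the allyl ester C–O bond re-formed. Joining the two quaternary carbons intramolecularly is the most reliable way to make this bond; the gain is a simple ester of a dienyl alcohol. The forward rearrangement needs a masked ketone, enolisation of an α-branched ester and control of the face of C7.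

**12 to 6 and 9.** The C7–C7a bond is cut. Conjugate addition anti to the C3a silyloxy group sets C7a absolutely and delivers the ketone as a regiodefined enol ether. The forward step must favour 1,4-addition and avoid proton transfer that would expel the silyloxy group.

**9 to 8 to 7.** The bond from C1 to its methyl group, then the C–I bond, are cut. The methyl group is needed on C1 both as a substituent of the target and as a control element in the rearrangement. The coupling must be run without base.

**6 to 4 and 5; 4 to 3; 3 to 1.** The ester C–O bond, the diene C3–C4 bond and finally the C–I and C–H bonds across the former alkyne are cut. This leads to a five-carbon propargylic alcohol and an acid chloride. The geometry of the trisubstituted alkene is of no consequence, because C6 receives two vinyl groups.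

## Other disconnections considered

**Alternative 1:** The cut is the ring-fusion bond C3a–C7a. In the forward sense the cross-conjugated E,E-dienone A2 would be protonated by a chiral Brønsted acid, the pentadienyl cation would close by conrotatory 4π electrocyclisation, and triethylsilane would reduce the oxyallyl cation to give the saturated all-trans ketone A1.

- In its favour: ring B and all four of its stereocentres arise in one step from an acyclic, convergently assembled dienone. The trans relation C3a/C7a follows from orbital symmetry, which is equal in reliability to the steric relay of the chosen plan. The absolute configuration would come from a catalyst and not from a stoichiometric chiral building block, and on that point it would be the better plan.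
- Against it here: A2 is an unpolarised dialkyl dienone, a substrate class that cyclises only under strong acid, whereas chiral acid catalysis is established for activated dienones. Hydride interception under the same chiral acid is a further untested demand. A1 also carries only oxygenated one- and two-carbon arms, so C7, C6, the butenyl group and ring A would all remain to be built.
- Comparison: the hard part of the structure, the quaternary pair, is untouched, and the step count would be clearly higher than in the chosen plan.

**Alternative 2:** The cut is C6–C7, with C4=C5 formed as an O–C4 bond breaks. The silyl ketene acetal of the 6-alkenyl δ-lactone A4 would rearrange through the boat transition state imposed by the ring, contracting the lactone to the ring A acid A3.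

- In its favour: both quaternary centres and ring A are formed in one pericyclic step. The ketene acetal geometry is fixed by the lactone ring, C7 is tied to C7a by that ring, and C6 follows from the alkene geometry. No group selection is needed and the styryl group is already in place, so no arylation step is required. On control of the quaternary pair it is, in principle, the better plan, and it builds two stereocentres in its key step where the chosen plan builds one.
- Against it here: A4 needs a tertiary allylic carbinol carbon C4 of defined configuration and a stereodefined trisubstituted diene that distinguishes ethyl from styryl at C6, which is about as hard as the original problem. The boat transition state must join two fully substituted carbons, and the tertiary allylic C4–O bond can ionise before it rearranges. Ring B would then have to be annulated from the alkyne and silyloxymethyl arms onto a congested ring A, with C1 set late.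
- Comparison: mechanistically the more elegant plan, but worse on substrate access and on step count.

**Alternative 3:** The cuts are C3a–C4 and the bond from C3 to its ethyl group. A but-1-en-2-ylcopper reagent would add to C3a of the 4,5-trans enone A6 anti to the C7a arm, and the enolate would be ethylated at C3 to give the all-trans ketone A5.

- In its favour: a dependable trans,trans relay and a convergent step. It is the same reaction type as step 9 of the chosen plan, so the two are equal on mechanism. A6 is less hindered at C7a than 17 and should accept the cuprate more readily, which is a point for the alternative.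
- Against it as the key disconnection: it solves only the easier half. From A5, C7 would still need its ethyl group, the dienyl ester and the sigmatropic shift. That requires protecting the ketone, and it leaves C7a flanked by two sp3 carbons that each turn only a hydrogen toward C7, so no face of C7 is preferred. A6 would also need its own source of absolute configuration.
- Comparison: similar or slightly greater length. The chosen plan uses the same operation but places it after the quaternary centre C7 is in place, so that the enol ether from the first conjugate addition can mask the ketone and steer C7.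

Key step: step 10

Assumption: (4S)-4-(tert-butyldimethylsilyloxy)cyclopent-2-en-1-one (7) is taken as a commercial, enantiomerically pure building block; its C4 oxygen is the only source of absolute configuration in the route.

## Route

Step 1
Reactants: 1 pent-2-yn-1-ol
Product: 3 (2Z)-3-iodopent-2-en-1-ol, via cyclic sodium alkenylalanate 2 (not isolated)
Conditions: NaAlH2(OCH2CH2OMe)2, THF, 0 → 23 °C; EtOAc; then I2, THF, –78 → 0 °C
Reagents that add atoms: iodine, II
Why: Hydroxyl-directed trans-hydroalumination of the propargylic alcohol places aluminium on C3 in chelate 2, and iodinolysis of the C–Al bond with retention gives the Z iodide.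

Step 2
Reactants: 3 (2Z)-3-iodopent-2-en-1-ol
Product: 4 (2Z)-3-ethylpenta-2,4-dien-1-ol
Conditions: CH2=CHSnBu3, PdCl2(MeCN)2 (3 mol %), DMF, 23 °C
Reagents that add atoms: tributyl(ethenyl)stannane, C=C[Sn](CCCC)(CCCC)CCCC
Why: Stille coupling of an alkenyl iodide proceeds with retention and tolerates the free allylic hydroxyl; the alkene geometry is in any case irrelevant later, because C6 receives two vinyl groups.

Step 3
Reactants: 4 (2Z)-3-ethylpenta-2,4-dien-1-ol; 5 butanoyl chloride
Product: 6 (2Z)-3-ethylpenta-2,4-dien-1-yl butanoate
Conditions: pyridine, DMAP (cat.), CH2Cl2, 0 °C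
Reagents that add atoms: none
Why: Acylation of a primary allylic alcohol by an acid chloride under nucleophilic catalysis.

Step 4
Reactants: 7 (4S)-4-[(tert-butyldimethylsilyl)oxy]cyclopent-2-en-1-one
Product: 8 (4S)-4-[(tert-butyldimethylsilyl)oxy]-2-iodocyclopent-2-en-1-one
Conditions: I2, pyridine–CH2Cl2 (1:1), 0 → 23 °C
Reagents that add atoms: iodine, II
Why: α-Iodination of the enone by conjugate addition of pyridine, iodination of the enolate and E1cB loss of pyridine; the silyloxy-bearing carbon is not involved and keeps its configuration.

Step 5
Reactants: 8 (4S)-4-[(tert-butyldimethylsilyl)oxy]-2-iodocyclopent-2-en-1-one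
Product: 9 (4S)-4-[(tert-butyldimethylsilyl)oxy]-2-methylcyclopent-2-en-1-one
Conditions: SnMe4, Pd2(dba)3 (2.5 mol %), AsPh3, CuI (10 mol %), NMP, 60 °C
Reagents that add atoms: tetramethylstannane, C[Sn](C)(C)C
Why: Stille methylation of the α-iodoenone with a zerovalent palladium catalyst under neutral conditions, which avoids base-induced loss of the β-silyloxy group.

Step 6
Reactants: 6 (2Z)-3-ethylpenta-2,4-dien-1-yl butanoate; 9 (4S)-4-[(tert-butyldimethylsilyl)oxy]-2-methylcyclopent-2-en-1-one
Product: 12 (2Z)-3-ethylpenta-2,4-dien-1-yl 2-[(1S,5S)-5-{[tert-butyl(dimethyl)silyl]oxy}-2-methyl-3-[(trimethylsilyl)oxy]cyclopent-2-en-1-yl]butanoate (both epimers at the butanoate α-carbon), via lithium enolate of the dienyl butanoate 10 (not isolated), via lithium cyclopentenolate adduct 11 (not isolated)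
Conditions: LiN(i-Pr)2, THF, –78 °C; 9, –78 °C; then Me3SiCl, Et3N, –78 → 0 °C
Reagents that add atoms: chlorotrimethylsilane, C[Si](C)(C)Cl
Why: Kinetic Michael addition of the lithium ester enolate to C7a from the face anti to the C3a silyloxy group sets C7a; silylation fixes the regiodefined enolate as the tetrasubstituted enol ether C1=C2, and the mixed centre C7 is planarised in step 7.

Step 7
Reactants: 12 (2Z)-3-ethylpenta-2,4-dien-1-yl 2-[(1S,5S)-5-{[tert-butyl(dimethyl)silyl]oxy}-2-methyl-3-[(trimethylsilyl)oxy]cyclopent-2-en-1-yl]butanoate
Product: 15 (2R)-2-[(1R,5S)-5-{[tert-butyl(dimethyl)silyl]oxy}-2-methyl-3-oxocyclopentyl]-2,3-diethyl-3-ethenylpent-4-enoic acid (epimers at the methyl-bearing carbon C1), via silyl ketene acetal 13 (not isolated), via rearranged trimethylsilyl ester 14 (not isolated)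
Conditions: KN(SiMe3)2, toluene, –78 °C; Me3SiCl; –78 → 90 °C; then 1 M HCl, THF, 0 → 23 °C
Reagents that add atoms: none
Why: Ireland–Claisen rearrangement: the tetrasubstituted silyl ketene acetal 13 undergoes the [3,3] shift on heating and joins C7 to C6, and because C6 ends up with two vinyl groups neither ketene acetal geometry nor chair/boat topology has a stereochemical consequence, so only the face of C7 matters. In the rotamer with C7a–H eclipsing the ketene acetal (least 1,3-allylic strain) the cyclopentene stands across the π plane, the in-plane methyl on the enol ether carbon C1 covers one face, and the allyl terminus should add to the other face, flanked only by C3a–H, which corresponds to (7R). The enol ether also keeps the ketone from being enolised, and the acid work-up hydrolyses the silyl ester and the enol ether.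

Step 8
Reactants: 15 (2R)-2-[(1R,5S)-5-{[tert-butyl(dimethyl)silyl]oxy}-2-methyl-3-oxocyclopentyl]-2,3-diethyl-3-ethenylpent-4-enoic acid
Product: 17 methyl (2R)-2,3-diethyl-3-ethenyl-2-[(1R,5S)-5-methyl-4-oxocyclopent-2-en-1-yl]pent-4-enoate, via methyl ester silyloxy ketone 16 (not isolated)
Conditions: MeI (1.2 equiv), DBU (1.1 equiv), MeCN, 0 °C; then DBU (2 equiv), 23 °C
Reagents that add atoms: iodomethane, CI
Why: Carboxylate O-methylation is followed by DBU-induced E1cB loss of silanolate from the C3 enolate, which gives the C3=C3a enone; the same base equilibrates C1 so that the methyl group lies trans to the bulky C7a chain.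

Step 9
Reactants: 17 methyl (2R)-2,3-diethyl-3-ethenyl-2-[(1R,5S)-5-methyl-4-oxocyclopent-2-en-1-yl]pent-4-enoate; 18 2-bromobut-1-ene
Product: 22 methyl (2R)-2-[(1R,2R,3S,5S)-2-(but-1-en-2-yl)-3-ethyl-5-methyl-4-oxocyclopentyl]-2,3-diethyl-3-ethenylpent-4-enoate, via butenyllithium reagent 19 (not isolated), via lithium dibutenylcuprate 20 (not isolated), via lithium enolate of the adduct 21 (not isolated)
Conditions: 18, t-BuLi (2 equiv), Et2O, –78 °C; CuI (0.5 equiv), –40 °C; 17, –78 °C; then EtI, HMPA, –78 → 0 °C
Reagents that add atoms: iodoethane, CCI
Why: Halogen–lithium exchange and cuprate formation are followed by conjugate addition to C3a anti to the C7a chain, and the regiodefined C3 enolate is ethylated anti to the new butenyl group (conjugate addition–enolate alkylation), which completes the all-trans ring B.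

Step 10
Reactants: 22 methyl (2R)-2-[(1R,2R,3S,5S)-2-(but-1-en-2-yl)-3-ethyl-5-methyl-4-oxocyclopentyl]-2,3-diethyl-3-ethenylpent-4-enoate
Product: 23 methyl (1S,3S,3aR,6S,7R,7aR)-6-ethenyl-3,4,6,7-tetraethyl-1-methyl-2-oxo-2,3,3a,6,7,7a-hexahydro-1H-indene-7-carboxylate
Conditions: RuCl2(H2IMes)(PCy3)(=CHPh) (second-generation Grubbs catalyst, 10 mol %), toluene (5 mM), 80 °C, static argon atmosphere (ethene not purged)
Reagents that add atoms: none
Why: Phosphine loss gives the 14-electron carbene, which exchanges onto one of the two C6 vinyl groups (Ru=CH–C6); [2+2] addition to the C4 methylene alkene, with C4 bonding to the carbene carbon, gives a ruthenacyclobutane that cycloreverts to the C4=C5 alkene and Ru=CH2, and ethene is lost when the methylidene re-enters the cycle. The closest known reaction type is diastereotopic-group-selective (desymmetrising) ring-closing metathesis of gem-divinyl carbons to cyclohexenes with a trisubstituted double bond. Ring A closes as a six-membered carbocycle by alkene metathesis between two chains held trans on C3a and C7a, so the trans ring fusion is preset, no other ring size is possible (the two vinyl groups cannot close onto each other) and the two quaternary carbons in the tether favour the reactive rotamer. C6 is the only new stereocentre and its configuration is decided by which vinyl group enters the ring. In the product-like half-chair the C7 ester is equatorial and the C7 ethyl axial, the reacting vinyl lies anti to the ester, and the (6S) product keeps the spare vinyl pseudo-axial next to the ester and the C6 ethyl pseudo-equatorial next to the C7 ethyl. The step therefore needs diastereotopic-group selectivity, and the only substrate element that can supply it is the C7 centre; since ethyl and vinyl are close in size, this bias is expected to be modest and its sense is not certain. Ethene is kept in the vessel so that the two alkylidenes interconvert faster than they cyclise and the difference between the two closing transition states is fully expressed; the C6 epimers are diastereomers and should be separable. Chemoselectivity is secure, because the only other alkene, once formed, is trisubstituted and inert.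

Step 11
Reactants: 23 methyl (1S,3S,3aR,6S,7R,7aR)-6-ethenyl-3,4,6,7-tetraethyl-1-methyl-2-oxo-2,3,3a,6,7,7a-hexahydro-1H-indene-7-carboxylate; 24 iodobenzene
Product: 25 methyl (1S,3S,3aR,6S,7R,7aR)-3,4,6,7-tetraethyl-1-methyl-2-oxo-6-[(E)-2-phenylethenyl]-2,3,3a,6,7,7a-hexahydro-1H-indene-7-carboxylate
Conditions: Pd(OAc)2 (5 mol %), n-Bu4NCl, NaHCO3, DMF, 80 °C
Reagents that add atoms: none
Why: Heck reaction: phenylpalladium iodide adds across the terminal vinyl group with phenyl on the CH2 carbon, and since C6 bears no hydrogen, β-hydride elimination can only give the E-styrene; the trisubstituted C4=C5 is too hindered to insert.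

Step 12
Reactants: 25 methyl (1S,3S,3aR,6S,7R,7aR)-3,4,6,7-tetraethyl-1-methyl-2-oxo-6-[(E)-2-phenylethenyl]-2,3,3a,6,7,7a-hexahydro-1H-indene-7-carboxylate
Product: 26 (1S,3S,3aR,6S,7R,7aR)-3,4,6,7-tetraethyl-1-methyl-2-oxo-6-[(E)-2-phenylethenyl]-2,3,3a,6,7,7a-hexahydro-1H-indene-7-carboxylic acid
Conditions: LiS-n-Pr, HMPA, 23 °C; then 1 M HCl
Reagents that add atoms: none
Why: SN2 dealkylation at the ester methyl carbon by thiolate bypasses the shielded acyl carbon; the ketone α-centres are already in the thermodynamically preferred all-trans arrangement, so the mildly basic medium should not change them.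

## Compound list

1 | pent-2-yn-1-ol | CCC#CCO | starting material
2 | sodium 3-ethyl-2,2-bis(2-methoxyethoxy)-2,5-dihydro-1,2-oxaluminol-2-uide (cyclic alkenylalanate) | CCC1=CCO[Al-]1(OCCOC)OCCOC.[Na+] | intermediate
3 | (2Z)-3-iodopent-2-en-1-ol | CC/C(I)=C/CO | intermediate
4 | (2Z)-3-ethylpenta-2,4-dien-1-ol | CC/C(C=C)=C/CO | intermediate
5 | butanoyl chloride | CCCC(=O)Cl | starting material
6 | (2Z)-3-ethylpenta-2,4-dien-1-yl butanoate | CCCC(=O)OC/C=C(/CC)C=C | intermediate
7 | (4S)-4-[(tert-butyldimethylsilyl)oxy]cyclopent-2-en-1-one | O=C1C=C[C@@H](O[Si](C)(C)C(C)(C)C)C1 | starting material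
8 | (4S)-4-[(tert-butyldimethylsilyl)oxy]-2-iodocyclopent-2-en-1-one | O=C1C(I)=C[C@@H](O[Si](C)(C)C(C)(C)C)C1 | intermediate
9 | (4S)-4-[(tert-butyldimethylsilyl)oxy]-2-methylcyclopent-2-en-1-one | O=C1C(C)=C[C@@H](O[Si](C)(C)C(C)(C)C)C1 | intermediate
10 | lithium enolate of (2Z)-3-ethylpenta-2,4-dien-1-yl butanoate (enolate geometry open) | [Li+].CCC=C([O-])OC/C=C(/CC)C=C | intermediate
11 | lithium (4S,5S)-enolate of the Michael adduct (C1=C2–OLi; C7 epimers) | [Li+].CCC(C(=O)OC/C=C(/CC)C=C)[C@H]1C(C)=C([O-])C[C@@H]1O[Si](C)(C)C(C)(C)C | intermediate
12 | (2Z)-3-ethylpenta-2,4-dien-1-yl 2-[(1S,5S)-5-{[tert-butyl(dimethyl)silyl]oxy}-2-methyl-3-[(trimethylsilyl)oxy]cyclopent-2-en-1-yl]butanoate (C7 epimers) | CCC(C(=O)OC/C=C(/CC)C=C)[C@H]1C(C)=C(O[Si](C)(C)C)C[C@@H]1O[Si](C)(C)C(C)(C)C | intermediate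
13 | trimethylsilyl ketene acetal of 12 (E/Z mixture at the ketene acetal) | CCC(=C(O[Si](C)(C)C)OC/C=C(/CC)C=C)[C@H]1C(C)=C(O[Si](C)(C)C)C[C@@H]1O[Si](C)(C)C(C)(C)C | intermediate
14 | trimethylsilyl (2R)-2-[(1R,5S)-5-{[tert-butyl(dimethyl)silyl]oxy}-2-methyl-3-[(trimethylsilyl)oxy]cyclopent-2-en-1-yl]-2,3-diethyl-3-ethenylpent-4-enoate | C=CC(C=C)(CC)[C@](CC)(C(=O)O[Si](C)(C)C)[C@H]1C(C)=C(O[Si](C)(C)C)C[C@@H]1O[Si](C)(C)C(C)(C)C | intermediate
15 | (2R)-2-[(1R,5S)-5-{[tert-butyl(dimethyl)silyl]oxy}-2-methyl-3-oxocyclopentyl]-2,3-diethyl-3-ethenylpent-4-enoic acid (epimers at the methyl-bearing ring carbon) | C=CC(C=C)(CC)[C@](CC)(C(=O)O)[C@H]1C(C)C(=O)C[C@@H]1O[Si](C)(C)C(C)(C)C | intermediate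
16 | methyl (2R)-2-[(1R,5S)-5-{[tert-butyl(dimethyl)silyl]oxy}-2-methyl-3-oxocyclopentyl]-2,3-diethyl-3-ethenylpent-4-enoate (epimers at the methyl-bearing ring carbon) | C=CC(C=C)(CC)[C@](CC)(C(=O)OC)[C@H]1C(C)C(=O)C[C@@H]1O[Si](C)(C)C(C)(C)C | intermediate
17 | methyl (2R)-2,3-diethyl-3-ethenyl-2-[(1R,5S)-5-methyl-4-oxocyclopent-2-en-1-yl]pent-4-enoate | C=CC(C=C)(CC)[C@](CC)(C(=O)OC)[C@@H]1C=CC(=O)[C@H]1C | intermediate
18 | 2-bromobut-1-ene | C=C(Br)CC | starting material
19 | but-1-en-2-yllithium | [Li]C(=C)CC | intermediate
20 | lithium di(but-1-en-2-yl)cuprate (monovalent copper) | [Li+].C=C(CC)[Cu-]C(=C)CC | intermediate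
21 | lithium enolate (C3=C2–OLi) of methyl (2R)-2-[(1R,2R,5S)-2-(but-1-en-2-yl)-5-methyl-4-oxocyclopentyl]-2,3-diethyl-3-ethenylpent-4-enoate | [Li+].C=CC(C=C)(CC)[C@](CC)(C(=O)OC)[C@@H]1[C@@H](C(=C)CC)C=C([O-])[C@H]1C | intermediate
22 | methyl (2R)-2-[(1R,2R,3S,5S)-2-(but-1-en-2-yl)-3-ethyl-5-methyl-4-oxocyclopentyl]-2,3-diethyl-3-ethenylpent-4-enoate | C=CC(C=C)(CC)[C@](CC)(C(=O)OC)[C@@H]1[C@@H](C(=C)CC)[C@H](CC)C(=O)[C@H]1C | intermediate
23 | methyl (1S,3S,3aR,6S,7R,7aR)-6-ethenyl-3,4,6,7-tetraethyl-1-methyl-2-oxo-2,3,3a,6,7,7a-hexahydro-1H-indene-7-carboxylate | CCC1=C[C@@](C=C)(CC)[C@](CC)(C(=O)OC)[C@@H]2[C@@H]1[C@H](CC)C(=O)[C@H]2C | intermediate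
24 | iodobenzene | Ic1ccccc1 | starting material
25 | methyl (1S,3S,3aR,6S,7R,7aR)-3,4,6,7-tetraethyl-1-methyl-2-oxo-6-[(E)-2-phenylethenyl]-2,3,3a,6,7,7a-hexahydro-1H-indene-7-carboxylate | CCC1=C[C@@](/C=C/c2ccccc2)(CC)[C@](CC)(C(=O)OC)[C@@H]2[C@@H]1[C@H](CC)C(=O)[C@H]2C | intermediate
26 | (1S,3S,3aR,6S,7R,7aR)-3,4,6,7-tetraethyl-1-methyl-2-oxo-6-[(E)-2-phenylethenyl]-2,3,3a,6,7,7a-hexahydro-1H-indene-7-carboxylic acid | CCC1=C[C@@](/C=C/c2ccccc2)(CC)[C@](CC)(C(=O)O)[C@@H]2[C@@H]1[C@H](CC)C(=O)[C@H]2C | target

## Step count and least certain steps

Total step count: 12. Longest linear sequence: 10 steps (from 1 through steps 1, 2, 3 and 6 to 12); the branch from 7 has 9 steps (steps 4 to 12).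

**Step 10 (key step).** The most likely failure is insufficient discrimination between the two diastereotopic vinyl groups: the bias from C7 rests on the small size difference between ethyl and vinyl and could even oppose the (6S) closure. A second problem is slow closure between a 1,1-disubstituted alkene and two neopentyl-type vinyl groups, with gradual catalyst decay.

Fallback: the stereochemical decision is moved from the substrate to the reagent. Setting out from 22, the closure would be run with a stereogenic-at-metal complex Mo(N-2,6-i-Pr2C6H3)(CHCMe2Ph)(2,5-Me2C4H2N)(OAr*), made in the flask from the bis(pyrrolide) and one antipode of the monosilylated 3,3'-dibromo-octahydrobinaphthol Ar*OH, in benzene at 22 °C. This catalyst class is known to tell apart the two vinyl groups of an ethyl-bearing gem-divinyl quaternary carbon. Both antipodes of Ar*OH would be tried and the matched one kept. The fallback comes back at 23 and no new compound arises (F0).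

**Step 7.** The most likely failure is poor or reversed facial selection at C7, since the rotamer model is the only guide and the alternative rotamer would expose the other face. Incomplete enolisation of the α-branched ester is a lesser concern.

Fallback, useful if the face on the C1 side turns out to be preferred: the two C7 substituents are brought in the opposite order.
- Setting out from 4 and 9, 4 would be acetylated (Ac2O, pyridine) to (2Z)-3-ethylpenta-2,4-dien-1-yl acetate F1.
- Its lithium enolate (LiN(i-Pr)2, THF, –78 °C) would be added to 9 and trapped with t-BuMe2SiCl/HMPA to give the bis(silyl) adduct F2.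
- Ireland–Claisen rearrangement (LiN(i-Pr)2, Me3SiCl, THF, –78 → 60 °C; aqueous work-up) would give the acid F3, in which C6 is already quaternary and C7 still bears hydrogen.
- Its dianion (LiN(i-Pr)2, 2.5 equiv, THF–HMPA, 0 → 40 °C) would be ethylated with EtI to the acid F4.
- 1 M HCl in THF would hydrolyse the enol ether and return to 15.

Because the ethyl group would now enter from the face that the pentadienyl unit takes in step 7, the configuration at C7 is the opposite of that from the direct route.

**Step 6.** The most likely failures are competing 1,2-addition of the lithium enolate to the α-methyl enone, or proton transfer from the CH2 next to the carbonyl, which would expel the silyloxy group.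

Fallback: a Lewis-acid Mukaiyama–Michael addition of a neutral donor. Setting out from 6, the enolate 10 would be silylated (Me3SiCl, –78 °C) to the silyl ketene acetal F5, which is freed from salts below –20 °C so that its own [3,3] shift cannot begin. It would then be combined with 9 and catalytic Me3SiOTf in CH2Cl2 at –78 °C; silyl transfer to the enone oxygen gives 12 directly, where the fallback comes back to the route.

**Step 9.** The most likely failure is proton exchange between the copper–lithium enolate and product before the slow ethylation, with loss of regiocontrol, C3 epimers or over-alkylation.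

Fallback: the ethyl group is placed on the enone before the conjugate addition. Setting out from 17, iodination (I2, pyridine–CH2Cl2) would give the α-iodoenone F6, and B-alkyl Suzuki coupling (BEt3, PdCl2(dppf), Cs2CO3, DMF–H2O, 50 °C) the 2-ethyl enone F7. Addition of cuprate 20 (Et2O, –78 °C), protonation on work-up and equilibration of the new C3 centre with DBU would return to 22.

## Further compounds

F0 | step 10 | none | none
F1 | step 7 | (2Z)-3-ethylpenta-2,4-dien-1-yl acetate | CC(=O)OC/C=C(/CC)C=C
F2 | step 7 | (2Z)-3-ethylpenta-2,4-dien-1-yl 2-[(1S,5S)-3,5-bis{[tert-butyl(dimethyl)silyl]oxy}-2-methylcyclopent-2-en-1-yl]acetate | O=C(C[C@H]1C(C)=C(O[Si](C)(C)C(C)(C)C)C[C@@H]1O[Si](C)(C)C(C)(C)C)OC/C=C(/CC)C=C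
F3 | step 7 | 2-[(1S,5S)-3,5-bis{[tert-butyl(dimethyl)silyl]oxy}-2-methylcyclopent-2-en-1-yl]-3-ethenyl-3-ethylpent-4-enoic acid (epimers at C2 of the acid) | C=CC(C=C)(CC)C(C(=O)O)[C@H]1C(C)=C(O[Si](C)(C)C(C)(C)C)C[C@@H]1O[Si](C)(C)C(C)(C)C
F4 | step 7 | (2R)-2-[(1R,5S)-3,5-bis{[tert-butyl(dimethyl)silyl]oxy}-2-methylcyclopent-2-en-1-yl]-2,3-diethyl-3-ethenylpent-4-enoic acid | C=CC(C=C)(CC)[C@](CC)(C(=O)O)[C@H]1C(C)=C(O[Si](C)(C)C(C)(C)C)C[C@@H]1O[Si](C)(C)C(C)(C)C
F5 | step 6 | [(1-{[(2Z)-3-ethylpenta-2,4-dien-1-yl]oxy}but-1-en-1-yl)oxy](trimethyl)silane (E/Z mixture at the ketene acetal) | CCC=C(O[Si](C)(C)C)OC/C=C(/CC)C=C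
F6 | step 9 | methyl (2R)-2,3-diethyl-3-ethenyl-2-[(1S,5S)-3-iodo-5-methyl-4-oxocyclopent-2-en-1-yl]pent-4-enoate | C=CC(C=C)(CC)[C@](CC)(C(=O)OC)[C@@H]1C=C(I)C(=O)[C@H]1C
F7 | step 9 | methyl (2R)-2,3-diethyl-3-ethenyl-2-[(1R,5S)-3-ethyl-5-methyl-4-oxocyclopent-2-en-1-yl]pent-4-enoate | C=CC(C=C)(CC)[C@](CC)(C(=O)OC)[C@@H]1C=C(CC)C(=O)[C@H]1C
A1 | alternative 1 | (2S,3R,4R,5S)-3-(2-{[tert-butyl(diphenyl)silyl]oxy}ethyl)-5-ethyl-2-methyl-4-({[tri(propan-2-yl)silyl]oxy}methyl)cyclopentan-1-one | CC(C)(C)[Si](c1ccccc1)(c1ccccc1)OCC[C@@H]2[C@@H](CO[Si](C(C)C)(C(C)C)C(C)C)[C@H](CC)C(=O)[C@H]2C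
A2 | alternative 1 | (2E,5E)-8-{[tert-butyl(diphenyl)silyl]oxy}-3-ethyl-5-methyl-1-{[tri(propan-2-yl)silyl]oxy}octa-2,5-dien-4-one | C/C(=C\CCO[Si](c1ccccc1)(c1ccccc1)C(C)(C)C)C(=O)/C(CC)=C/CO[Si](C(C)C)(C(C)C)C(C)C
A3 | alternative 2 | (1R,2S,5R,6S)-5-[(2S)-1-{[tert-butyl(dimethyl)silyl]oxy}butan-2-yl]-1,2,4-triethyl-2-[(E)-2-phenylethenyl]-6-[(trimethylsilyl)ethynyl]cyclohex-3-ene-1-carboxylic acid | CCC1=C[C@@](/C=C/c2ccccc2)(CC)[C@](CC)(C(=O)O)[C@@H](C#C[Si](C)(C)C)[C@@H]1[C@H](CC)CO[Si](C)(C)C(C)(C)C
A4 | alternative 2 | 5-[(2S)-1-{[tert-butyl(dimethyl)silyl]oxy}butan-2-yl]-3,6-diethyl-6-[(3E)-2-ethyl-4-phenylbuta-1,3-dien-1-yl]-4-[(trimethylsilyl)ethynyl]oxan-2-one with the ring carbons C4 and C5 of the oxanone configured as in A3 (lactone carbinol carbon, α-carbon and the geometry of the 1,2-alkene left open) | CCC1C(=O)OC(CC)(C=C(CC)/C=C/c2ccccc2)[C@@H]([C@H](CC)CO[Si](C)(C)C(C)(C)C)[C@@H]1C#C[Si](C)(C)C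
A5 | alternative 3 | methyl 2-[(1R,2R,3S,5S)-2-(but-1-en-2-yl)-3-ethyl-5-methyl-4-oxocyclopentyl]acetate | COC(=O)C[C@@H]1[C@@H](C(=C)CC)[C@H](CC)C(=O)[C@H]1C
A6 | alternative 3 | methyl 2-[(1R,5S)-5-methyl-4-oxocyclopent-2-en-1-yl]acetate | COC(=O)C[C@@H]1C=CC(=O)[C@H]1C
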